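Take the flat end of a run's product curve, divide it by the free catalyst charged, and carry that number from flask to flask.

| setting | dusk | noon | dawn | flask |
|---|---|---|---|---|
| substrate | 0.10 M | 0.10 M | 0.050 M | 0.10 M |
| coupling partner | 0.18 M | 0.18 M | 0.18 M | 0.180 M |
| free catalyst | 0.21 mM | 0.46 mM | 0.31 mM | 0.31 mM |
| remark | run made earlier | run made earlier | run made earlier |  |
| time |  |  |  | 50 min |

- dusk (time / min: intermediate / %, product / %, substrate / %): 5.00: 33.5, 2.0, 63.3; 8.00: 33.7, 4.1, 61.6; 12.0: 32.4, 5.0, 61.3; 20.0: 33.3, 5.7, 60.6; 40.0: 32.3, 5.2, 60.2; 60.0: 32.3, 6.1, 59.9
- noon (time / min: intermediate / %, product / %, substrate / %): 4.00: 33.2, 4.6, 61.4; 12.0: 31.5, 8.8, 58.2; 20.0: 30.8, 11.3, 56.7; 30.0: 30.0, 12.0, 55.2; 50.0: 30.1, 12.1, 55.6; 60.0: 29.6, 12.3, 55.8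
- dawn (time / min: intermediate / %, product / %, substrate / %): 5.00: 34.6, 3.8, 61.9; 10.0: 32.3, 6.1, 61.4; 15.0: 31.9, 7.1, 59.7; 30.0: 31.7, 9.4, 58.7; 60.0: 31.5, 9.3, 58.0

(scatter of a reading: 0.5 percentage points)

- percentages count the substrate that a species holds: one homo dimer or idle adduct counts as two
- product is meant together with its idle adduct
- candidate steps: substrate + free catalyst <-> free catalyst + intermediate; substrate + product <-> idle adduct; coupling partner + free catalyst + intermediate -> free catalyst + product; free catalyst -> spent catalyst; 2 substrate -> homo dimer
- in an amount of product, one idle adduct counts as one product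

- the largest share of what was charged as substrate, at 50 min belongs to (substrate / product / intermediate)
- the largest share itself, whichever of these holds it, in percent of the substrate charged

1. Late product readings, as fractions of the substrate charged, give per mM of free catalyst 0.270 /mM at dusk, 0.264 /mM at noon and 0.302 /mM at dawn, so I carry their mean, 0.278 /mM, as the capacity, the fraction of the substrate charged that ends as product per mM of catalyst charged.

2. The first noon reading against the noon plateau of 12.1% reads, for first-order catalyst death, as a lifetime of 8.39 min.

3. The last dusk readings sum to 98.3%, with intermediate over substrate at 0.539, so in my first extreme version, with no product, the flask holds 63.9% substrate.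

4. In my second extreme version the catalyst keeps its early rate for 50 min, which makes 51.4% product and leaves 30.5% substrate.

5. The lifetime is shorter than the time, since 5.96 lifetimes pass, and the unfinished work lies 2.59 powers of ten down, so I take the full capacity: product 8.63%, substrate 58.3%, the largest share.

6. The forecast gives substrate at 58.2%, holding that “the plateau tracks the catalyst charged”.

7. The flask gives substrate at 58.1%.

    substrate + free catalyst ⇌ free catalyst + intermediate (K = 0.540, k = 170 /M/s)
    substrate + product ⇌ idle adduct, settled at all times (K = 2.20 /M)
    coupling partner + free catalyst + intermediate → free catalyst + product (k = 8.90 /M²/s)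
    free catalyst → spent catalyst (k = 0.00180 /s)
    2 substrate → homo dimer (k = 3.40 × 10⁻⁵ /M/s)

The flask holds 8.78% of product, against the 8.63% from the capacity. The main reason the flask still holds substrate is the way back from free catalyst + intermediate to substrate + free catalyst: without that way back the flask's substrate goes from 58.1% to 0%. In the neighbour flask with 0.0770 mM of free catalyst, the capacity gives 2.14% of product, and that flask holds 2.23%.

All runs were computed for an exercise; noise was put on by code.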